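**Strategy**

The saturated ring of the tetralin (C1, C2, C3, C4, C4a, C8a) is cut at C1–C2 and C3–C4, exploiting that C1 and C4 both flank the dimethoxybenzo ring and that the C2/C3 substituents are cis. C1, C4, C4a and C8a are the four-membered ring of 4,5-dimethoxybenzocyclobutenol; C2/C3 are the olefin of (5R)-5-(l-menthyloxy)furan-2(5H)-one. In one operation, thermal 4π ring opening and endo [4+2] capture insert C2–C3 into the four-membered ring (two-carbon ring expansion) and fix both CH2O-bearing stereocentres. The remaining C1 hydroxyl is then exchanged for the aryl group, trans to C2, by Friedel–Crafts arylation; reduction and O-methylation finish.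

Key step: step 3

Remark: tetralin numbering of the target is used (C1 aryl-bearing, C2 and C3 methoxymethyl-bearing, C4 the benzylic CH2). The target is (1R,2S,3R), that is 1,2-trans and 2,3-cis. In the lactone intermediates, tetralin C1, C2, C3 correspond to C9, C9a, C3a. Compound 5 is assumed to be purchased.

**Step 1**
Reactants: 1 2-bromo-4,5-dimethoxybenzaldehyde
Product: 2 2-(2-bromo-4,5-dimethoxyphenyl)oxirane (racemic)
Conditions: Me3S+ I−, NaH, DMSO/THF, 0 °C → rt
Reagents that add atoms: trimethylsulfonium iodide, C[S+](C)C.[I-]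
Why: Corey–Chaykovsky epoxidation of a non-enolisable aryl aldehyde; the new stereocentre is racemic and is erased in step 3.

**Step 2**
Reactants: 2 2-(2-bromo-4,5-dimethoxyphenyl)oxirane
Product: 4 4,5-dimethoxybenzocyclobuten-1-ol (racemic; 3,4-dimethoxybicyclo[4.2.0]octa-1,3,5-trien-7-ol), via aryllithium epoxide 3 (not isolated)
Conditions: n-BuLi, THF, −78 °C; MgBr2·OEt2, −78 → 0 °C; H2O
Reagents that add atoms: none
Why: Parham-type cyclisation of an o-bromostyrene oxide: bromine–lithium exchange is faster than epoxide opening at −78 °C, MgBr2 activates the epoxide and the aryl-metal closes the four-membered ring to the benzylic alcohol; the carbinol centre is racemic and is destroyed in step 3.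

**Step 3**
Reactants: 4 4,5-dimethoxybenzocyclobuten-1-ol; 5 (5R)-5-{[(1R,2S,5R)-5-methyl-2-(propan-2-yl)cyclohexyl]oxy}furan-2(5H)-one
Product: 7 (3R,3aR,9R,9aR)-9-hydroxy-6,7-dimethoxy-3-[(1R,2S,5R)-menthyloxy]-3a,4,9,9a-tetrahydronaphtho[2,3-c]furan-1(3H)-one, via (E)-hydroxy-o-quinodimethane 6 (not isolated)
Conditions: 4 (1 equiv), 5 (1.5 equiv), toluene, 110 °C, degassed, sealed tube
Reagents that add atoms: none
Why: Heating opens the cyclobutenol by conrotatory 4π electrocyclic ring opening with the hydroxyl rotating outward, and the resulting (E)-dienol 6 is trapped by the butenolide in a [4+2] cycloaddition, so that the two olefinic carbons are inserted between the two sp3 carbons of the four-membered ring. The closest known reaction type is the thermolysis of benzocyclobutenols in the presence of acrylate-type dienophiles, combined with the Diels–Alder reaction of 5-alkoxybutenolides with reactive dienes. The six-membered carbocycle is closed by a concerted suprafacial cycloaddition (bonds C9–C9a and C3a–C4 of 7, which are C1–C2 and C3–C4 of the tetralin), and the lactone ring is brought in intact by the dienophile. C9a and C3a are cis because the ring olefin is (Z), and their absolute configuration follows from addition to the face of 5 anti to the menthyloxy group at the acetal carbon; the carbinol centre C9 is set by the endo transition state, which places the outward hydroxyl cis to the lactone carbonyl. The step needs regiocontrol, because the two lactone carbons later become identical methoxymethyl groups and the regioisomer would lead into the enantiomeric series: the hydroxyl donor puts the largest HOMO coefficient on the methylene terminus, which bonds to the β-carbon of the enone (ortho rule). Endo/exo control is not required, since C9 is ionised in step 4.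

**Step 4**
Reactants: 7 hydroxy lactone; 8 1,2-dimethoxybenzene (veratrole)
Product: 9 (3R,3aR,9R,9aS)-9-(3,4-dimethoxyphenyl)-6,7-dimethoxy-3-[(1R,2S,5R)-menthyloxy]-3a,4,9,9a-tetrahydronaphtho[2,3-c]furan-1(3H)-one
Conditions: HBF4·OEt2 (1.1 equiv), 8 (5 equiv), CH2Cl2, −78 → −20 °C
Reagents that add atoms: none
Why: Friedel–Crafts alkylation through a benzylic cation stabilised by the para methoxy group at C6; veratrole attacks para to one of its methoxy groups on the convex face, anti to the C9a–carbonyl bond of the cis-fused lactone, which sets C9 (tetralin C1) trans to C2, and both C9 epimers of 7 converge.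

**Step 5**
Reactants: 9 aryl lactone
Product: 10 [(1R,2S,3R)-1-(3,4-dimethoxyphenyl)-6,7-dimethoxy-1,2,3,4-tetrahydronaphthalene-2,3-diyl]dimethanol
Conditions: LiAlH4, THF, 0 °C → rt; H2O/NaOH work-up
Reagents that add atoms: none
Why: Hydride reduction of the lactone and of the aldehyde unmasked when the ring-opened menthyl hemiacetal collapses should give the cis 1,4-diol and free menthol; no stereocentre is touched, since the transient aldehydes are reduced faster than they enolise.

**Step 6**
Reactants: 10 diol
Product: 11 (1R,2S,3R)-1-(3,4-dimethoxyphenyl)-6,7-dimethoxy-2,3-bis(methoxymethyl)-1,2,3,4-tetrahydronaphthalene (target)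
Conditions: NaH, MeI, THF/DMF, 0 °C → rt
Reagents that add atoms: iodomethane, CI
Why: Williamson etherification of both primary alkoxides; no stereocentre is involved.

**Compound list**

1 | 2-bromo-4,5-dimethoxybenzaldehyde | COc1cc(Br)c(C=O)cc1OC | starting material
2 | 2-(2-bromo-4,5-dimethoxyphenyl)oxirane (racemic) | COc1cc(Br)c(cc1OC)C1CO1 | intermediate
3 | 2-(2-lithio-4,5-dimethoxyphenyl)oxirane (racemic) | [Li]c1cc(OC)c(OC)cc1C1CO1 | intermediate (not isolated)
4 | 4,5-dimethoxybenzocyclobuten-1-ol (racemic) | COc1cc2CC(O)c2cc1OC | intermediate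
5 | (5R)-5-{[(1R,2S,5R)-5-methyl-2-(propan-2-yl)cyclohexyl]oxy}furan-2(5H)-one | O=C1C=C[C@H](O[C@@H]2C[C@H](C)CC[C@H]2C(C)C)O1 | starting material
6 | (E)-(3,4-dimethoxy-6-methylidenecyclohexa-2,4-dien-1-ylidene)methanol | O/C=C1\C=C(OC)C(OC)=CC1=C | intermediate (not isolated)
7 | (3R,3aR,9R,9aR)-9-hydroxy-6,7-dimethoxy-3-[(1R,2S,5R)-menthyloxy]-3a,4,9,9a-tetrahydronaphtho[2,3-c]furan-1(3H)-one | O[C@H]1c2cc(OC)c(OC)cc2C[C@H]2[C@H](O[C@@H]3C[C@H](C)CC[C@H]3C(C)C)OC(=O)[C@@H]12 | intermediate
8 | 1,2-dimethoxybenzene | COc1ccccc1OC | starting material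
9 | (3R,3aR,9R,9aS)-9-(3,4-dimethoxyphenyl)-6,7-dimethoxy-3-[(1R,2S,5R)-menthyloxy]-3a,4,9,9a-tetrahydronaphtho[2,3-c]furan-1(3H)-one | COc1ccc(cc1OC)[C@@H]1c2cc(OC)c(OC)cc2C[C@H]2[C@H](O[C@@H]3C[C@H](C)CC[C@H]3C(C)C)OC(=O)[C@@H]12 | intermediate
10 | [(1R,2S,3R)-1-(3,4-dimethoxyphenyl)-6,7-dimethoxy-1,2,3,4-tetrahydronaphthalene-2,3-diyl]dimethanol | OC[C@@H]1Cc2cc(OC)c(OC)cc2[C@@H](c2ccc(OC)c(OC)c2)[C@@H]1CO | intermediate
11 | (1R,2S,3R)-1-(3,4-dimethoxyphenyl)-6,7-dimethoxy-2,3-bis(methoxymethyl)-1,2,3,4-tetrahydronaphthalene | COC[C@@H]1Cc2cc(OC)c(OC)cc2[C@@H](c2ccc(OC)c(OC)c2)[C@@H]1COC | target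

Total step count: 6
Longest linear sequence: 6 steps (1 → 2 → 4 → 7 → 9 → 10 → 11)

**Steps most likely to fail**

Step 3. The free dienol may revert, tautomerise to the o-methylbenzaldehyde or dimerise faster than it is captured by the moderately reactive butenolide, and regiocontrol may erode. Fallback, setting out from 4: silylation (TBSCl, imidazole, DMF) should give tert-butyl[(3,4-dimethoxybicyclo[4.2.0]octa-1,3,5-trien-7-yl)oxy]dimethylsilane F1, whose silyloxy-o-quinodimethane cannot tautomerise and carries the same outward donor. Heating F1 with 5 in toluene should give the O-silyl ether of 7 F2. Under the acid conditions of step 4 with 8, F2 should ionise with loss of the silanol and be arylated, coming back to the route at 9.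

Step 4. The benzylic cation may lose the C9a proton to give the conjugated dihydronaphthalene lactone, or the acid may cleave the menthyl acetal, before arylation occurs. Fallback, setting out from 7: the carbonyl and the acetal are removed first. LiAlH4 in THF should give (1R,2S,3R)-2,3-bis(hydroxymethyl)-6,7-dimethoxy-1,2,3,4-tetrahydronaphthalen-1-ol F3, and NaH/MeI should give (1R,2S,3R)-1,6,7-trimethoxy-2,3-bis(methoxymethyl)-1,2,3,4-tetrahydronaphthalene F4. Ionisation of the benzylic methyl ether of F4 (BF3·OEt2, excess 8, CH2Cl2, −40 °C) and arylation anti to the C2 substituent should come back to the route directly at 11.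

Step 2. Butyllithium may open the epoxide before halogen–metal exchange is complete, or the metal alkoxide of the product may undergo electrocyclic opening on warming. Fallback, setting out from 1: Wittig methylenation (Ph3PCH3 Br, KOtBu, THF) should give 1-bromo-2-ethenyl-4,5-dimethoxybenzene F5. Bromo-etherification (NBS, MeOH), with methanol opening the bromonium ion at the benzylic carbon, should give 1-bromo-2-(2-bromo-1-methoxyethyl)-4,5-dimethoxybenzene F6. Parham cycloalkylation (n-BuLi, THF, −100 °C → rt), in which the aryllithium displaces the primary bromide, should give 3,4,7-trimethoxybicyclo[4.2.0]octa-1,3,5-triene F7, which carries no alkoxide. Heated with 5 as in step 3, F7 should give the O-methyl ether of 7 F8, which under the conditions of step 4 loses methanol and is arylated by 8, coming back to the route at 9.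

**Further compounds**

F1 | step 3 | tert-butyl[(3,4-dimethoxybicyclo[4.2.0]octa-1,3,5-trien-7-yl)oxy]dimethylsilane (racemic) | COc1cc2CC(O[Si](C)(C)C(C)(C)C)c2cc1OC
F2 | step 3 | (3R,3aR,9R,9aR)-9-[(tert-butyldimethylsilyl)oxy]-6,7-dimethoxy-3-[(1R,2S,5R)-menthyloxy]-3a,4,9,9a-tetrahydronaphtho[2,3-c]furan-1(3H)-one | CC(C)(C)[Si](C)(C)O[C@H]1c2cc(OC)c(OC)cc2C[C@H]2[C@H](O[C@@H]3C[C@H](C)CC[C@H]3C(C)C)OC(=O)[C@@H]12
F3 | step 4 | (1R,2S,3R)-2,3-bis(hydroxymethyl)-6,7-dimethoxy-1,2,3,4-tetrahydronaphthalen-1-ol | O[C@H]1c2cc(OC)c(OC)cc2C[C@@H](CO)[C@H]1CO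
F4 | step 4 | (1R,2S,3R)-1,6,7-trimethoxy-2,3-bis(methoxymethyl)-1,2,3,4-tetrahydronaphthalene | CO[C@H]1c2cc(OC)c(OC)cc2C[C@@H](COC)[C@H]1COC
F5 | step 2 | 1-bromo-2-ethenyl-4,5-dimethoxybenzene | COc1cc(Br)c(C=C)cc1OC
F6 | step 2 | 1-bromo-2-(2-bromo-1-methoxyethyl)-4,5-dimethoxybenzene (racemic) | COc1cc(Br)c(cc1OC)C(OC)CBr
F7 | step 2 | 3,4,7-trimethoxybicyclo[4.2.0]octa-1,3,5-triene (racemic) | COC1Cc2cc(OC)c(OC)cc21
F8 | step 2 | (3R,3aR,9R,9aR)-6,7,9-trimethoxy-3-[(1R,2S,5R)-menthyloxy]-3a,4,9,9a-tetrahydronaphtho[2,3-c]furan-1(3H)-one | CO[C@H]1c2cc(OC)c(OC)cc2C[C@H]2[C@H](O[C@@H]3C[C@H](C)CC[C@H]3C(C)C)OC(=O)[C@@H]12
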